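**Plan**

1. Numbering used: carbocycle C1–C10 (C10 = methyl-bearing ether carbon, C1 and C2 = its CH2CH2, C3=C4 with CO2Me on C4, C5 = ether CH, C6 = lactone O–CH, C7, C8 = acyloxy CH, C9); lactone carbons C11 and C12 with exocyclic C13.
2. Retrosynthetic cuts, in order: C11=C13 (elimination) and the C8–O acyl bond; then the C1–C10 and O–C5 bonds together; then C3–C4 (cross-coupling of a cyclopropyl group that holds C1–C3) and C4=C5 (olefination); C8–C9 (aldol); C11–C13 and C7–C8 (enolate hydroxymethylation and conjugate addition to a butenolide).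
3. Enabling feature: the 2,3,4,7-tetrahydrooxepine ring O–C10–C1–C2–C3=C4–C5 has one double bond flanked by two sp3 termini, the exact imprint of a (5+2) union of a C=O unit (C10=O) with a vinylcyclopropane (C5=C4–C3, with C1 and C2 in the three-membered ring); because C5 and C10 are already joined through C6–C9, the same event closes the oxepane ring (O, C5–C10) and the ten-membered carbocycle.
4. Forward order: trans-disubstituted butyrolactone first, then the C8–C10 ketone arm and the C5=C4–cyclopropane arm, then both seven-membered rings (and the carbocycle) in one step, then the C8 ester, the α-methylene lactone last.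
5. Stereochemistry: C6 is bought ((S)-5-(hydroxymethyl)furan-2(5H)-one); C7 and the auxiliary C11 are relayed from it by trans additions, C8 is set by L-proline, C5 by allylic strain from C6 and C10 by the bridge in the cycloaddition; both epoxide centres come from a Sharpless epoxidation.

Key step: step 13

Remark: the C3=C4 bond of the target carries no descriptor; inside the seven-membered ring it can only be ring-cis (formally E), which is what the cycloaddition should give; compounds 1, 12 and 18 and the simple reagents named are taken as purchasable.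

**Route**

Step 1
Reactants: 1 (S)-5-(hydroxymethyl)furan-2(5H)-one
Product: 2 (S)-5-{[(tert-butyldimethylsilyl)oxy]methyl}furan-2(5H)-one
Conditions: TBSCl, imidazole, DMF, 0 °C to rt
Reagents that add atoms: tert-butyldimethylsilyl chloride, CC(C)(C)[Si](C)(C)Cl
Why: Imidazole-promoted silylation protects the only hydroxyl so that the butenolide can serve as a Michael acceptor; no stereocentre is touched.

Step 2
Reactants: 2 (S)-5-{[(tert-butyldimethylsilyl)oxy]methyl}furan-2(5H)-one
Product: 3 (4R,5S)-5-{[(tert-butyldimethylsilyl)oxy]methyl}-4-vinyldihydrofuran-2(3H)-one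
Conditions: CH2=CHMgBr, CuBr·SMe2 (10 mol %), THF, −78 to −40 °C
Reagents that add atoms: vinylmagnesium bromide, C=C[Mg]Br
Why: Copper-catalysed conjugate addition of the vinyl Grignard reagent should occur anti to the C6 silyloxymethyl group, which sets C7 trans to C6 by substrate control.

Step 3
Reactants: 3 (4R,5S)-5-{[(tert-butyldimethylsilyl)oxy]methyl}-4-vinyldihydrofuran-2(3H)-one
Product: 4 (3R,4S,5S)-3-(hydroxymethyl)-5-{[(tert-butyldimethylsilyl)oxy]methyl}-4-vinyldihydrofuran-2(3H)-one
Conditions: LiN(iPr)2, THF, −78 °C; then CH2O (gas), −78 to −20 °C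
Reagents that add atoms: formaldehyde, C=O
Why: Aldol reaction of the lithium lactone enolate with monomeric formaldehyde should take place on the enolate face anti to the C7 vinyl group, giving the 7,11-trans hydroxymethyl lactone (C11 is removed again in step 19 and only has to be uniform).

Step 4
Reactants: 4 (3R,4S,5S)-3-(hydroxymethyl)-5-{[(tert-butyldimethylsilyl)oxy]methyl}-4-vinyldihydrofuran-2(3H)-one
Product: 5 C13 tert-butyldiphenylsilyl ether of 4 (all-trans lactone with C6–CH2OTBS and C7–vinyl and C11–CH2OTBDPS)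
Conditions: TBDPSCl, imidazole, DMF, rt
Reagents that add atoms: tert-butyldiphenylsilyl chloride, CC(C)(C)[Si](Cl)(c1ccccc1)c1ccccc1
Why: Silylation masks the future exocyclic methylene carbon C13 as a robust ether that survives every step up to step 18.

Step 5
Reactants: 5 C13 tert-butyldiphenylsilyl ether of 4
Product: 7 C8 aldehyde (all-trans lactone with C7–CHO), via secondary ozonide 6 (not isolated)
Conditions: O3, CH2Cl2, −78 °C; then PPh3, −78 °C to rt
Reagents that add atoms: ozone, [O-][O+]=O
Why: Ozonolysis with reductive work-up cleaves the only C=C bond to the C8 aldehyde under non-basic conditions that leave the epimerisable C7 centre trans.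

Step 6
Reactants: 7 C8 aldehyde
Product: 8 (8R)-β-hydroxy ketone (C7–CH(OH)–CH2–CO–CH3)
Conditions: L-proline (30 mol %), acetone/DMSO 1:4, rt
Reagents that add atoms: acetone, CC(C)=O
Why: In the proline-catalysed direct aldol reaction the acetone enamine should add to the Re face of the aldehyde through the carboxylic-acid-organised Zimmerman–Traxler-type transition state of L-proline, fixing (8R) under catalyst control while the α-branched aldehyde cannot self-condense.

Step 7
Reactants: 8 (8R)-β-hydroxy ketone
Product: 9 C8 tert-butyldimethylsilyl ether of 8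
Conditions: TBSOTf, 2,6-lutidine, CH2Cl2, −78 °C
Reagents that add atoms: tert-butyldimethylsilyl trifluoromethanesulfonate, CC(C)(C)[Si](C)(C)OS(=O)(=O)C(F)(F)F
Why: Silylation with the silyl triflate and a hindered base at low temperature caps the β-hydroxy ketone before retro-aldol, dehydration or translactonisation can occur.

Step 8
Reactants: 9 C8 tert-butyldimethylsilyl ether of 8
Product: 10 C5 primary alcohol
Conditions: HF·pyridine, pyridine, THF, 0 °C
Reagents that add atoms: none
Why: Buffered acid-fluoride desilylation is sterically selective, so the unhindered primary tert-butyldimethylsilyl ether should cleave much faster than the secondary one and than the tert-butyldiphenylsilyl ether.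

Step 9
Reactants: 10 C5 primary alcohol
Product: 11 C5 aldehyde
Conditions: Dess–Martin periodinane, CH2Cl2, 0 °C to rt
Reagents that add atoms: none
Why: Dess–Martin oxidation gives the α-acyloxy aldehyde under non-basic conditions, which should avoid epimerisation at C6 and leaves the ketone untouched.

Step 10
Reactants: 12 methyl 2-[bis(2,2,2-trifluoroethoxy)phosphoryl]acetate
Product: 13 methyl 2-bromo-2-[bis(2,2,2-trifluoroethoxy)phosphoryl]acetate
Conditions: NaH, THF, 0 °C; then N-bromosuccinimide, 0 °C
Reagents that add atoms: N-bromosuccinimide, O=C1CCC(=O)N1Br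
Why: Electrophilic α-bromination of the stabilised sodium phosphonoacetate anion gives the bromo olefination reagent.

Step 11
Reactants: 11 C5 aldehyde; 13 methyl 2-bromo-2-[bis(2,2,2-trifluoroethoxy)phosphoryl]acetate
Product: 14 (E)-α-bromoacrylate (C5=C4 with CO2Me cis to C6 and Br on C4)
Conditions: 13, KOtBu, 18-crown-6, THF, −78 °C; then 11
Reagents that add atoms: none
Why: Horner–Wadsworth–Emmons olefination of Still–Gennari type with the bis(trifluoroethyl) bromophosphonate is selective for the aldehyde over the methyl ketone and should give the (E)-α-bromoacrylate, in which the ester is cis to C6.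

Step 12
Reactants: 14 (E)-α-bromoacrylate
Product: 15 (Z)-2-cyclopropylacrylate (C5=C4(CO2Me)–cyclopropyl with CO2Me cis to C6; methyl ketone at C10)
Conditions: c-C3H5ZnBr, Pd(PPh3)4 (5 mol %), THF, 50 °C
Reagents that add atoms: cyclopropylzinc bromide, Br[Zn]C1CC1
Why: Negishi cross-coupling proceeds with retention of alkene geometry and turns the vinyl bromide into the vinylcyclopropane, and the organozinc reagent does not attack ketone, lactone or ester.

Step 13
Reactants: 15 (Z)-2-cyclopropylacrylate
Product: 16 silyl-protected 11-oxabicyclo[4.4.1]undec-3-ene-fused γ-lactone (target configuration at C5 C6 C7 C8 C10; C8–OTBS; C13–OTBDPS trans to C8)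
Conditions: [Rh(CO)2Cl]2 (5 mol %), AgSbF6 (10 mol %), ClCH2CH2Cl (0.01 M), 60 °C
Reagents that add atoms: none
Why: Proposed new method: a rhodium-catalysed hetero-(5+2) cycloaddition of the C10 ketone C=O with the vinylcyclopropane C5=C4–C3(C1,C2), in which monovalent rhodium binds the alkene and opens the cyclopropane C3–C1 bond to a trivalent σ-alkyl/π-allyl rhodacycle, the ketone held at the metal by the C6–C9 tether inserts into the Rh–C1 bond (C1–C10), and C–O reductive elimination at the allyl terminus C5 (O–C5) releases the ring-cis C3=C4 bond and the catalyst. The closest known reaction types are the rhodium-catalysed intramolecular (5+2) cycloadditions of vinylcyclopropanes with alkynes, alkenes and allenes, the aza variant with cyclopropyl imines, and the use of ketone C=O as 2π partner in cationic rhodium (2+2+2) cycloadditions; new are C=O as partner of a vinylcyclopropane and the bridged mode of union. The oxepane ring (O, C5–C10) closes by 7-exo C–O bond formation at the allyl terminus, and the tetrahydrooxepine ring (O, C10, C1–C5), and with it the ten-membered carbocycle, closes by the C1–C10 bond of the (5+2) union, the two seven-membered rings sharing the oxygen bridge. C5 is controlled by allylic 1,3-strain from C6: in the (Z)-enoate H6 lies in the alkene plane next to the ester, so the chelated metal and then the oxygen should arrive on the face of C5 that is syn to C7, which places C4 trans to the lactone oxygen on C6; C10 has no freedom, because once C5 is set only one face of the ketone lets O and C1 span the one-atom bridge. The step needs the ketone to react in preference to the lactone and ester carbonyls (only the ketone is tethered so that it can chelate the rhodacycle), insertion to outrun β-hydride loss from C2 (helped by the electron-poor cationic metal and high dilution), and C–O elimination at C5 and not at C3 (the C3 mode would need a nine-membered ring).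

Step 14
Reactants: 16 silyl-protected 11-oxabicyclo[4.4.1]undec-3-ene-fused γ-lactone
Product: 17 C8 alcohol (C13–OTBDPS retained)
Conditions: camphorsulfonic acid (20 mol %), MeOH, rt
Reagents that add atoms: none
Why: Acid-catalysed methanolysis should remove the secondary tert-butyldimethylsilyl ether while the far more acid-stable primary tert-butyldiphenylsilyl ether stays in place.

Step 15
Reactants: 18 (E)-2-methylbut-2-en-1-ol
Product: 19 [(2R,3R)-2,3-dimethyloxiran-2-yl]methanol
Conditions: Ti(OiPr)4 (5 mol %), D-(−)-diethyl tartrate (6 mol %), t-BuOOH, 4 Å molecular sieves, CH2Cl2, −20 °C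
Reagents that add atoms: tert-butyl hydroperoxide, CC(C)(C)OO
Why: Katsuki–Sharpless asymmetric epoxidation with D-(−)-diethyl tartrate should deliver oxygen to one alkene face and set both epoxide centres as (2R,3R), the trans relation of CH2OH and the C3 methyl coming from the (E)-alkene.

Step 16
Reactants: 19 [(2R,3R)-2,3-dimethyloxiran-2-yl]methanol
Product: 20 (2S,3R)-2,3-dimethyloxirane-2-carboxylic acid
Conditions: RuCl3 (2 mol %), NaIO4, CCl4/MeCN/H2O, rt
Reagents that add atoms: sodium periodate, [Na+].[O-]I(=O)(=O)=O; water, O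
Why: Ruthenium tetroxide oxidation (RuCl3/NaIO4) converts the primary alcohol into the acid without opening the epoxide; the descriptor at C2 changes only because the priority of C1 changes.

Step 17
Reactants: 17 C8 alcohol; 20 (2S,3R)-2,3-dimethyloxirane-2-carboxylic acid
Product: 22 C8 (2S,3R)-2,3-dimethyloxirane-2-carboxylate (C13–OTBDPS retained), via mixed anhydride 21 (not isolated)
Conditions: 20, 2,4,6-Cl3C6H2COCl, Et3N, toluene, rt; then 17, DMAP, toluene, 40 °C
Reagents that add atoms: 2,4,6-trichlorobenzoyl chloride, O=C(Cl)c1c(Cl)cc(Cl)cc1Cl (in intermediate 21 only)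
Why: Yamaguchi esterification through the mixed anhydride should acylate the hindered secondary C8 alcohol with the α-quaternary acid, which cannot epimerise.

Step 18
Reactants: 22 C8 (2S,3R)-2,3-dimethyloxirane-2-carboxylate
Product: 23 C13 primary alcohol
Conditions: Bu4NF, AcOH, THF, 0 °C to rt
Reagents that add atoms: none
Why: Fluoride desilylation buffered with acetic acid should free the primary C13 alcohol without opening the epoxy ester.

Step 19
Reactants: 23 C13 primary alcohol
Product: 25 CNP0240298.1 (target), via C13 mesylate 24 (not isolated)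
Conditions: MsCl, Et3N, CH2Cl2, 0 °C to rt
Reagents that add atoms: methanesulfonyl chloride, CS(=O)(=O)Cl (in intermediate 24 only)
Why: Mesylation of the primary alcohol and in situ E1cB elimination across C11–C13 should give the α-methylene lactone and remove the auxiliary C11 stereocentre.

**Compound list**

1 | (S)-5-(hydroxymethyl)furan-2(5H)-one | O=C1O[C@H](CO)C=C1 | starting material
2 | (S)-5-{[(tert-butyldimethylsilyl)oxy]methyl}furan-2(5H)-one | O=C1O[C@H](CO[Si](C)(C)C(C)(C)C)C=C1 | intermediate
3 | (4R,5S)-5-{[(tert-butyldimethylsilyl)oxy]methyl}-4-vinyldihydrofuran-2(3H)-one | O=C1O[C@H](CO[Si](C)(C)C(C)(C)C)[C@@H](C=C)C1 | intermediate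
4 | (3R,4S,5S)-3-(hydroxymethyl)-5-{[(tert-butyldimethylsilyl)oxy]methyl}-4-vinyldihydrofuran-2(3H)-one | O=C1O[C@H](CO[Si](C)(C)C(C)(C)C)[C@@H](C=C)[C@@H]1CO | intermediate
5 | C13 tert-butyldiphenylsilyl ether of 4 (all-trans lactone) | O=C1O[C@H](CO[Si](C)(C)C(C)(C)C)[C@@H](C=C)[C@@H]1CO[Si](c1ccccc1)(c1ccccc1)C(C)(C)C | intermediate
6 | secondary ozonide of 5 (1,2,4-trioxolan-3-yl on C7, mixture at the ozonide carbon) | O=C1O[C@H](CO[Si](C)(C)C(C)(C)C)[C@@H](C2OOCO2)[C@@H]1CO[Si](c1ccccc1)(c1ccccc1)C(C)(C)C | intermediate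
7 | C8 aldehyde (all-trans lactone with C7–CHO) | O=C1O[C@H](CO[Si](C)(C)C(C)(C)C)[C@@H](C=O)[C@@H]1CO[Si](c1ccccc1)(c1ccccc1)C(C)(C)C | intermediate
8 | (8R)-β-hydroxy ketone | O=C1O[C@H](CO[Si](C)(C)C(C)(C)C)[C@@H]([C@H](O)CC(C)=O)[C@@H]1CO[Si](c1ccccc1)(c1ccccc1)C(C)(C)C | intermediate
9 | C8 tert-butyldimethylsilyl ether of 8 | O=C1O[C@H](CO[Si](C)(C)C(C)(C)C)[C@@H]([C@H](O[Si](C)(C)C(C)(C)C)CC(C)=O)[C@@H]1CO[Si](c1ccccc1)(c1ccccc1)C(C)(C)C | intermediate
10 | C5 primary alcohol | O=C1O[C@H](CO)[C@@H]([C@H](O[Si](C)(C)C(C)(C)C)CC(C)=O)[C@@H]1CO[Si](c1ccccc1)(c1ccccc1)C(C)(C)C | intermediate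
11 | C5 aldehyde | O=C1O[C@H](C=O)[C@@H]([C@H](O[Si](C)(C)C(C)(C)C)CC(C)=O)[C@@H]1CO[Si](c1ccccc1)(c1ccccc1)C(C)(C)C | intermediate
12 | methyl 2-[bis(2,2,2-trifluoroethoxy)phosphoryl]acetate | COC(=O)CP(=O)(OCC(F)(F)F)OCC(F)(F)F | starting material
13 | methyl 2-bromo-2-[bis(2,2,2-trifluoroethoxy)phosphoryl]acetate (racemic) | COC(=O)C(Br)P(=O)(OCC(F)(F)F)OCC(F)(F)F | intermediate
14 | (E)-α-bromoacrylate (CO2Me cis to C6) | O=C1O[C@H](/C=C(\C(=O)OC)Br)[C@@H]([C@H](O[Si](C)(C)C(C)(C)C)CC(C)=O)[C@@H]1CO[Si](c1ccccc1)(c1ccccc1)C(C)(C)C | intermediate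
15 | (Z)-2-cyclopropylacrylate (vinylcyclopropane–ketone substrate) | O=C1O[C@H](/C=C(\C(=O)OC)C2CC2)[C@@H]([C@H](O[Si](C)(C)C(C)(C)C)CC(C)=O)[C@@H]1CO[Si](c1ccccc1)(c1ccccc1)C(C)(C)C | intermediate
16 | silyl-protected 11-oxabicyclo[4.4.1]undec-3-ene-fused γ-lactone | CC(C)(C)[Si](OC[C@@H]1C(=O)O[C@H]2[C@H]1[C@H](O[Si](C)(C)C(C)(C)C)C[C@]1(C)CCC=C(C(=O)OC)[C@H]2O1)(c1ccccc1)c1ccccc1 | intermediate
17 | C8 alcohol | CC(C)(C)[Si](OC[C@@H]1C(=O)O[C@H]2[C@H]1[C@H](O)C[C@]1(C)CCC=C(C(=O)OC)[C@H]2O1)(c1ccccc1)c1ccccc1 | intermediate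
18 | (E)-2-methylbut-2-en-1-ol | C/C=C(\C)CO | starting material
19 | [(2R,3R)-2,3-dimethyloxiran-2-yl]methanol | OC[C@@]1(C)O[C@@H]1C | intermediate
20 | (2S,3R)-2,3-dimethyloxirane-2-carboxylic acid | OC(=O)[C@@]1(C)O[C@@H]1C | intermediate
21 | mixed anhydride of 20 with 2,4,6-trichlorobenzoic acid | O=C(OC(=O)[C@@]1(C)O[C@@H]1C)c1c(Cl)cc(Cl)cc1Cl | intermediate
22 | C8 (2S,3R)-2,3-dimethyloxirane-2-carboxylate, C13–OTBDPS | CC(C)(C)[Si](OC[C@@H]1C(=O)O[C@H]2[C@H]1[C@H](OC(=O)[C@@]1(C)O[C@@H]1C)C[C@]1(C)CCC=C(C(=O)OC)[C@H]2O1)(c1ccccc1)c1ccccc1 | intermediate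
23 | C13 primary alcohol | OC[C@@H]1C(=O)O[C@H]2[C@H]1[C@H](OC(=O)[C@@]1(C)O[C@@H]1C)C[C@]1(C)CCC=C(C(=O)OC)[C@H]2O1 | intermediate
24 | C13 mesylate | CS(=O)(=O)OC[C@@H]1C(=O)O[C@H]2[C@H]1[C@H](OC(=O)[C@@]1(C)O[C@@H]1C)C[C@]1(C)CCC=C(C(=O)OC)[C@H]2O1 | intermediate
25 | CNP0240298.1 | C=C1C(=O)O[C@H]2[C@H]1[C@H](OC(=O)[C@@]1(C)O[C@@H]1C)C[C@]1(C)CCC=C(C(=O)OC)[C@H]2O1 | target

**Step count**

Total steps: 19. Longest linear sequence: 16 (steps 1–9, 11–14, 17–19).

**Steps most likely to fail**

1. Step 13 (proposed new method). The ketone may fail to insert into the rhodium–carbon bond, so that β-hydride elimination or plain isomerisation of the vinylcyclopropane takes over; facial control at C5 may also be incomplete. The fallback sets out from 9 and comes back at 16, and makes the three bonds one at a time by known reactions. Addition of CH2=CHCH2CH2MgBr with CeCl3 (THF, −78 °C) to the ketone of 9 gives the but-3-enyl tertiary alcohol F1 with the C10 configuration of the target, separated from its C10 epimer (C1–C10 bond). HF·pyridine frees the C5 primary alcohol F2, and Dess–Martin oxidation gives the C5 aldehyde F3. Knoevenagel condensation with trimethyl phosphonoacetate (TiCl4, N-methylmorpholine, THF) gives the alkylidene phosphonoacetate F4. Base-catalysed intramolecular oxa-Michael addition of the tertiary alcohol (KOtBu cat., THF) closes the oxepane ring to the phosphonoacetate ether F5 (O–C5 bond). Ozonolysis of the terminal alkene (O3; PPh3) gives the C3 aldehyde F6, and an intramolecular Horner–Wadsworth–Emmons reaction (LiCl, DBU, MeCN) forms C3=C4 and delivers 16.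

2. Step 6. The catalyst may not override the intrinsic facial bias of the α-branched aldehyde (poor selectivity at C8), and the amine may trigger β-elimination of the lactone carboxylate or epimerisation at C7. The fallback sets out from 7 and comes back at 9. Brown methallylation with (+)-Ipc2B(2-methylallyl) (Et2O, −78 °C; NaBO3 work-up) gives the (8R)-homoallylic alcohol F7 under reagent control without any amine. Silylation (TBSOTf, 2,6-lutidine) gives the silyl ether F8, and ozonolysis of its 1,1-disubstituted alkene (O3; PPh3) gives ketone 9.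

3. Step 11. The bromo-olefination may show incomplete E/Z selectivity, and the α-acyloxy aldehyde may epimerise at C6 under the basic conditions; any geometric impurity is carried through the coupling. The fallback sets out from 11 and comes back at 15, leaving out 13 and 14 and the cross-coupling. Methyl cyclopropylacetate is deprotonated (LiN(iPr)2, THF, −78 °C) and C-phosphinylated with bis(2,2,2-trifluoroethyl) chlorophosphite to give the phosphonite F9, which is oxidised (H2O2) to the α-cyclopropyl phosphonate F10. Still–Gennari olefination of 11 with F10 (KN(SiMe3)2, 18-crown-6, THF, −78 °C) gives the (Z)-2-cyclopropylacrylate 15 directly.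

**Further compounds**

F1 | step 13 | but-3-enyl tertiary alcohol from 9 (target configuration at C10) | O=C1O[C@H](CO[Si](C)(C)C(C)(C)C)[C@@H]([C@H](O[Si](C)(C)C(C)(C)C)C[C@@](C)(O)CCC=C)[C@@H]1CO[Si](c1ccccc1)(c1ccccc1)C(C)(C)C
F2 | step 13 | C5 primary alcohol of F1 | O=C1O[C@H](CO)[C@@H]([C@H](O[Si](C)(C)C(C)(C)C)C[C@@](C)(O)CCC=C)[C@@H]1CO[Si](c1ccccc1)(c1ccccc1)C(C)(C)C
F3 | step 13 | C5 aldehyde of F2 | O=C1O[C@H](C=O)[C@@H]([C@H](O[Si](C)(C)C(C)(C)C)C[C@@](C)(O)CCC=C)[C@@H]1CO[Si](c1ccccc1)(c1ccccc1)C(C)(C)C
F4 | step 13 | alkylidene phosphonoacetate (Knoevenagel adduct, alkene isomers) | O=C1O[C@H](C=C(C(=O)OC)P(=O)(OC)OC)[C@@H]([C@H](O[Si](C)(C)C(C)(C)C)C[C@@](C)(O)CCC=C)[C@@H]1CO[Si](c1ccccc1)(c1ccccc1)C(C)(C)C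
F5 | step 13 | oxepane phosphonoacetate ether (oxa-Michael adduct, mixture at C4) | CC(C)(C)[Si](OC[C@@H]1C(=O)O[C@H]2[C@H]1[C@H](O[Si](C)(C)C(C)(C)C)C[C@](C)(CCC=C)O[C@@H]2C(C(=O)OC)P(=O)(OC)OC)(c1ccccc1)c1ccccc1
F6 | step 13 | C3 aldehyde of F5 | CC(C)(C)[Si](OC[C@@H]1C(=O)O[C@H]2[C@H]1[C@H](O[Si](C)(C)C(C)(C)C)C[C@](C)(CCC=O)O[C@@H]2C(C(=O)OC)P(=O)(OC)OC)(c1ccccc1)c1ccccc1
F7 | step 6 | (8R)-homoallylic alcohol (2-methylallyl adduct of 7) | O=C1O[C@H](CO[Si](C)(C)C(C)(C)C)[C@@H]([C@H](O)CC(C)=C)[C@@H]1CO[Si](c1ccccc1)(c1ccccc1)C(C)(C)C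
F8 | step 6 | C8 tert-butyldimethylsilyl ether of F7 | O=C1O[C@H](CO[Si](C)(C)C(C)(C)C)[C@@H]([C@H](O[Si](C)(C)C(C)(C)C)CC(C)=C)[C@@H]1CO[Si](c1ccccc1)(c1ccccc1)C(C)(C)C
F9 | step 11 | methyl 2-[bis(2,2,2-trifluoroethoxy)phosphanyl]-2-cyclopropylacetate (racemic) | COC(=O)C(C1CC1)P(OCC(F)(F)F)OCC(F)(F)F
F10 | step 11 | methyl 2-[bis(2,2,2-trifluoroethoxy)phosphoryl]-2-cyclopropylacetate (racemic) | COC(=O)C(C1CC1)P(=O)(OCC(F)(F)F)OCC(F)(F)F
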